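The synthesis rests on cutting ring C of the flavonol back to a five-membered furanone. The O1–C2(aryl)–C3(OH)–C4(=O) sequence of ring C holds the atoms of an aurone's O1–C2(=CH–aryl)–C3(=O) unit plus one oxygen. Bromine addition to the exocyclic alkene followed by hydroxide turns the benzofuranone into the 3-hydroxychromone in one operation, forming O1–C2 and the C3–OH bond. The substrate is the Z-aurone benzylated at O4, O7, O3′ and O5′. It is built without regiochemical ambiguity from an allyl-masked acetophenone via a chalcone and Hg(OAc)2 cyclisation. Hydrogenolysis finishes the synthesis.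

Key step: step 10

Remark: in aurone 12 the only unsubstituted ring A carbon is C5 (C6 carries the methoxy group); this C5–H is where competing aromatic bromination must be avoided, and it becomes C6 of chromone 14.
Remark: dibromide 13 is drawn as one enantiomer of the racemic anti adduct; both of its stereocentres disappear within the same step.

Step 1
Reactants: 1 2′,6′-dihydroxy-4′-methoxyacetophenone
Product: 2 1-[2-(allyloxy)-6-hydroxy-4-methoxyphenyl]ethan-1-one
Conditions: allyl bromide (1.05 equiv), K2CO3 (1.1 equiv), acetone, reflux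
Reagents that add atoms: allyl bromide, C=CCBr
Why: Williamson ether synthesis in which the two hydroxyls of symmetric 1 are equivalent, and after the first allylation the remaining hydroxyl is held in a hydrogen bond to the ketone, which should stop the reaction at the mono-ether.

Step 2
Reactants: 2 1-[2-(allyloxy)-6-hydroxy-4-methoxyphenyl]ethan-1-one
Product: 4 1-[2-(allyloxy)-3,6-dihydroxy-4-methoxyphenyl]ethan-1-one, via aryl sulfate 3 (not isolated)
Conditions: K2S2O8, aq KOH, pyridine, 0 → 20 °C; then aq HCl, Na2SO3, 85 °C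
Reagents that add atoms: potassium peroxodisulfate, [K+].[K+].[O-]S(=O)(=O)OOS(=O)(=O)[O-]
Why: Elbs persulfate oxidation, in which the phenoxide of the only free hydroxyl attacks a peroxide oxygen through its para carbon C3 and acid hydrolysis of sulfate 3 releases the quinol, so the new oxygen is placed next to the masked oxygen that later becomes O1.

Step 3
Reactants: 4 1-[2-(allyloxy)-3,6-dihydroxy-4-methoxyphenyl]ethan-1-one
Product: 5 1-[2-(allyloxy)-3,6-bis(benzyloxy)-4-methoxyphenyl]ethan-1-one
Conditions: BnBr (2.4 equiv), K2CO3, DMF, N2, 60 °C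
Reagents that add atoms: benzyl bromide, BrCc1ccccc1
Why: Exhaustive Williamson benzylation of both free phenols, which needs no selectivity because the future ring oxygen is still allylated, the hydrogen-bonded 6-hydroxyl reacting on warming in DMF.

Step 4
Reactants: 5 1-[2-(allyloxy)-3,6-bis(benzyloxy)-4-methoxyphenyl]ethan-1-one
Product: 6 1-[3,6-bis(benzyloxy)-2-hydroxy-4-methoxyphenyl]ethan-1-one
Conditions: Pd(PPh3)4 (5 mol %), morpholine, THF, rt
Reagents that add atoms: none
Why: Tsuji–Trost deallylation, in which zerovalent palladium ionises only the allyl aryl ether to a π-allyl complex that morpholine intercepts, leaving the benzyl ethers, the methyl ether and the ketone untouched.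

Step 5
Reactants: 7 3,5-dihydroxy-4-methoxybenzoic acid
Product: 8 benzyl 3,5-bis(benzyloxy)-4-methoxybenzoate
Conditions: BnBr (3.5 equiv), K2CO3, DMF, 60 °C
Reagents that add atoms: benzyl bromide, BrCc1ccccc1
Why: Williamson alkylation of both phenols together with O-alkylation of the carboxylate, so no partial protection has to be controlled.

Step 6
Reactants: 8 benzyl 3,5-bis(benzyloxy)-4-methoxybenzoate
Product: 9 [3,5-bis(benzyloxy)-4-methoxyphenyl]methanol
Conditions: LiAlH4, THF, 0 °C → rt; aq NaOH work-up
Reagents that add atoms: none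
Why: Hydride reduction of the benzyl ester to the primary alcohol, the aryl benzyl and methyl ethers being inert to LiAlH4.

Step 7
Reactants: 9 [3,5-bis(benzyloxy)-4-methoxyphenyl]methanol
Product: 10 3,5-bis(benzyloxy)-4-methoxybenzaldehyde
Conditions: activated MnO2 (10 equiv), CH2Cl2, rt
Reagents that add atoms: none
Why: Oxidation of a benzylic alcohol with activated MnO2, which should stop at the aldehyde without touching the ethers.

Step 8
Reactants: 6 1-[3,6-bis(benzyloxy)-2-hydroxy-4-methoxyphenyl]ethan-1-one; 10 3,5-bis(benzyloxy)-4-methoxybenzaldehyde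
Product: 11 (E)-1-[3,6-bis(benzyloxy)-2-hydroxy-4-methoxyphenyl]-3-[3,5-bis(benzyloxy)-4-methoxyphenyl]prop-2-en-1-one
Conditions: KOH (50% aq), EtOH/THF, rt
Reagents that add atoms: none
Why: Claisen–Schmidt condensation, in which the methyl ketone enolate adds to the non-enolisable aldehyde and E1cB dehydration gives the thermodynamically preferred E-enone, while the benzyl group on O6′ leaves only the hydrogen-bonded 2′-hydroxyl free.

Step 9
Reactants: 11 (E)-1-[3,6-bis(benzyloxy)-2-hydroxy-4-methoxyphenyl]-3-[3,5-bis(benzyloxy)-4-methoxyphenyl]prop-2-en-1-one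
Product: 12 (Z)-4,7-bis(benzyloxy)-2-[3,5-bis(benzyloxy)-4-methoxybenzylidene]-6-methoxybenzofuran-3(2H)-one
Conditions: Hg(OAc)2 (1.1 equiv), pyridine, 110 °C
Reagents that add atoms: none
Why: Oxidative cyclisation of a 2′-hydroxychalcone with divalent mercury, in which the phenoxide adds 5-exo-trig to the α-carbon of the mercury-activated alkene and loss of mercury metal and acetic acid restores the exocyclic double bond as the thermodynamically preferred Z isomer (aryl cis to O1, away from the C3 carbonyl).

Step 10
Reactants: 12 (Z)-4,7-bis(benzyloxy)-2-[3,5-bis(benzyloxy)-4-methoxybenzylidene]-6-methoxybenzofuran-3(2H)-one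
Product: 14 5,8-bis(benzyloxy)-2-[3,5-bis(benzyloxy)-4-methoxyphenyl]-3-hydroxy-7-methoxy-4H-chromen-4-one, via aurone dibromide 13 (not isolated)
Conditions: pyridinium tribromide (1.05 equiv), CH2Cl2, −20 → 0 °C, dark; evaporate; then KOH (4 equiv), H2O/EtOH/THF, 0 °C → rt; AcOH
Reagents that add atoms: potassium hydroxide, [K+].[OH-]
Why: Bromine from the tribromide adds across the exocyclic C2=CH bond to give 13; hydroxide then replaces the bromide on the ketal-type C2 (ionisation helped by the lone pair of O1), the hemiketal collapses to a phenoxide tethered to an α-bromobenzyl 1,2-diketone, the phenoxide oxygen displaces the benzylic bromide, and the chromane-3,4-dione enolises, so that former C2 becomes C3 and the benzylidene carbon becomes C2. The closest known reaction type is the Auwers flavonol synthesis from aurone dibromides. Ring C is closed in a 6-exo-tet mode, O1 attacking the sp3 benzylic carbon with bromide leaving outside the new ring. No stereocentre survives, since the two centres of 13 are erased by substitution and enolisation. The step needs addition to the alkene in preference to substitution of the C5–H of ring A; the substrate favours this because the alkene is an enol ether of O1 and should be the most nucleophilic π bond, C5 is shielded between the 4-benzyloxy and 6-methoxy groups, the ring A oxygens are cross-conjugated with the C3 ketone and ring B sits on an electron-poor enone. One equivalent of the mild tribromide at low temperature in the dark supports this and avoids benzylic radical bromination, and a water-rich base favours hydroxide over ethoxide at C2.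

Step 11
Reactants: 14 5,8-bis(benzyloxy)-2-[3,5-bis(benzyloxy)-4-methoxyphenyl]-3-hydroxy-7-methoxy-4H-chromen-4-one
Product: 15 2-(3,5-dihydroxy-4-methoxyphenyl)-3,5,8-trihydroxy-7-methoxy-4H-chromen-4-one
Conditions: H2 (1 atm), 10% Pd/C, THF/MeOH, rt; work-up under argon
Reagents that add atoms: none
Why: Catalytic hydrogenolysis should cleave the four benzylic C–O bonds while the methyl ethers and the tetrasubstituted, vinylogous-ester C2=C3 bond of the chromone stay intact, and exclusion of air during work-up protects the 5,8-quinol.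

Compound list
1 | 2′,6′-dihydroxy-4′-methoxyacetophenone | COc1cc(O)c(C(C)=O)c(O)c1 | starting material
2 | 1-[2-(allyloxy)-6-hydroxy-4-methoxyphenyl]ethan-1-one | COc1cc(O)c(C(C)=O)c(OCC=C)c1 | intermediate
3 | potassium 3-acetyl-2-(allyloxy)-4-hydroxy-6-methoxyphenyl sulfate | COc1cc(O)c(C(C)=O)c(OCC=C)c1OS(=O)(=O)[O-].[K+] | intermediate
4 | 1-[2-(allyloxy)-3,6-dihydroxy-4-methoxyphenyl]ethan-1-one | COc1cc(O)c(C(C)=O)c(OCC=C)c1O | intermediate
5 | 1-[2-(allyloxy)-3,6-bis(benzyloxy)-4-methoxyphenyl]ethan-1-one | COc1cc(OCc2ccccc2)c(C(C)=O)c(OCC=C)c1OCc1ccccc1 | intermediate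
6 | 1-[3,6-bis(benzyloxy)-2-hydroxy-4-methoxyphenyl]ethan-1-one | COc1cc(OCc2ccccc2)c(C(C)=O)c(O)c1OCc1ccccc1 | intermediate
7 | 3,5-dihydroxy-4-methoxybenzoic acid | COc1c(O)cc(C(=O)O)cc1O | starting material
8 | benzyl 3,5-bis(benzyloxy)-4-methoxybenzoate | COc1c(OCc2ccccc2)cc(C(=O)OCc2ccccc2)cc1OCc1ccccc1 | intermediate
9 | [3,5-bis(benzyloxy)-4-methoxyphenyl]methanol | COc1c(OCc2ccccc2)cc(CO)cc1OCc1ccccc1 | intermediate
10 | 3,5-bis(benzyloxy)-4-methoxybenzaldehyde | COc1c(OCc2ccccc2)cc(C=O)cc1OCc1ccccc1 | intermediate
11 | (E)-1-[3,6-bis(benzyloxy)-2-hydroxy-4-methoxyphenyl]-3-[3,5-bis(benzyloxy)-4-methoxyphenyl]prop-2-en-1-one | COc1cc(OCc2ccccc2)c(C(=O)/C=C/c2cc(OCc3ccccc3)c(OC)c(OCc3ccccc3)c2)c(O)c1OCc1ccccc1 | intermediate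
12 | (Z)-4,7-bis(benzyloxy)-2-[3,5-bis(benzyloxy)-4-methoxybenzylidene]-6-methoxybenzofuran-3(2H)-one | COc1c(OCc2ccccc2)cc(/C=C2\Oc3c(OCc4ccccc4)c(OC)cc(OCc4ccccc4)c3C2=O)cc1OCc1ccccc1 | intermediate
13 | 4,7-bis(benzyloxy)-2-bromo-2-{bromo[3,5-bis(benzyloxy)-4-methoxyphenyl]methyl}-6-methoxybenzofuran-3(2H)-one, racemic anti adduct, one enantiomer drawn | COc1c(OCc2ccccc2)cc([C@@H](Br)[C@]2(Br)Oc3c(OCc4ccccc4)c(OC)cc(OCc4ccccc4)c3C2=O)cc1OCc1ccccc1 | intermediate
14 | 5,8-bis(benzyloxy)-2-[3,5-bis(benzyloxy)-4-methoxyphenyl]-3-hydroxy-7-methoxy-4H-chromen-4-one | COc1cc(OCc2ccccc2)c2c(=O)c(O)c(-c3cc(OCc4ccccc4)c(OC)c(OCc4ccccc4)c3)oc2c1OCc1ccccc1 | intermediate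
15 | 2-(3,5-dihydroxy-4-methoxyphenyl)-3,5,8-trihydroxy-7-methoxy-4H-chromen-4-one | COc1cc(O)c2c(=O)c(O)c(-c3cc(O)c(OC)c(O)c3)oc2c1O | target

Total step count: 11.
Longest linear sequence: 8 steps (steps 1, 2, 3, 4, 8, 9, 10 and 11).

Steps most likely to fail

Step 10. Bromine may substitute the activated C5–H of ring A instead of adding to the alkene. The dibromide may also lose bromine or HBr back to aurone-type material, or undergo benzylic solvolysis before hydroxide opens the furanone, because the donor groups ortho and para to the ketone slow that opening. The fallback builds ring C in the reverse order with known chemistry and sets out from chalcone 11. Catalytic I2 in DMSO at 120 °C should close O1–C2 oxidatively to 5,8-bis(benzyloxy)-2-[3,5-bis(benzyloxy)-4-methoxyphenyl]-7-methoxy-4H-chromen-4-one F1. C3 of this flavone is then lithiated with lithium diisopropylamide in THF at −78 °C and trapped with B(OMe)3 to give dimethyl {5,8-bis(benzyloxy)-2-[3,5-bis(benzyloxy)-4-methoxyphenyl]-7-methoxy-4-oxo-4H-chromen-3-yl}boronate F2, which is not isolated. Oxidation with H2O2/AcOH should give 14, where the route is rejoined before step 11.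

Step 2. The persulfate oxidation may stall at low conversion, and the electron-rich quinol or its sulfate may be oxidised further to dark polymeric material in the alkaline medium. The allyl group may also be attacked by sulfate radicals. The fallback sets out from 2 and uses a Teuber oxidation with Fremy's salt, (KSO3)2NO, in phosphate-buffered aqueous acetone. This should give 2-acetyl-3-(allyloxy)-5-methoxy-1,4-benzoquinone F3, and reduction with Na2S2O4 should then deliver 4, where the route is rejoined before step 3.

Step 9. The mercury-mediated closure may go 6-endo to flavanone or flavone, or demercuration may remain incomplete at the hindered phenol. The fallback sets out from 6 and assembles the aurone from a preformed furanone. α-Bromination with CuBr2 in EtOAc/CHCl3 at reflux should give 1-[3,6-bis(benzyloxy)-2-hydroxy-4-methoxyphenyl]-2-bromoethan-1-one F4. NaOAc in EtOH then closes it to 4,7-bis(benzyloxy)-6-methoxybenzofuran-3(2H)-one F5. Condensation of F5 with aldehyde 10 on neutral Al2O3 in CH2Cl2 should give 12 directly, bypassing 11, and the route is rejoined before step 10.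

Further compounds
F1 | step 10 | 5,8-bis(benzyloxy)-2-[3,5-bis(benzyloxy)-4-methoxyphenyl]-7-methoxy-4H-chromen-4-one | COc1cc(OCc2ccccc2)c2c(=O)cc(-c3cc(OCc4ccccc4)c(OC)c(OCc4ccccc4)c3)oc2c1OCc1ccccc1
F2 | step 10 | dimethyl {5,8-bis(benzyloxy)-2-[3,5-bis(benzyloxy)-4-methoxyphenyl]-7-methoxy-4-oxo-4H-chromen-3-yl}boronate | COB(OC)c1c(-c2cc(OCc3ccccc3)c(OC)c(OCc3ccccc3)c2)oc2c(OCc3ccccc3)c(OC)cc(OCc3ccccc3)c2c1=O
F3 | step 2 | 2-acetyl-3-(allyloxy)-5-methoxy-1,4-benzoquinone | COC1=CC(=O)C(C(C)=O)=C(OCC=C)C1=O
F4 | step 9 | 1-[3,6-bis(benzyloxy)-2-hydroxy-4-methoxyphenyl]-2-bromoethan-1-one | COc1cc(OCc2ccccc2)c(C(=O)CBr)c(O)c1OCc1ccccc1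
F5 | step 9 | 4,7-bis(benzyloxy)-6-methoxybenzofuran-3(2H)-one | COc1cc(OCc2ccccc2)c2c(c1OCc1ccccc1)OCC2=O
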